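The route rests on cutting the A-C3–C9 bond of ring C. In that ring the ether bond O1–C11 and the bond A-C3–C9 lie 1,3 to each other across C10. The chain A-C3=A-C4–O1–C11–C10=C9 is therefore an aromatic Claisen array. Precursor 17 is the (11R)-quinolon-4-yl ether of a ring-D pyranol with an exocyclic 3-methylbutylidene group at C10, its chain cis to C11. Heating should break O1–C11, form A-C3–C9 on the same face and move the alkene into ring D. One operation thus joins both quinolone halves through carbon and relays the carbinol configuration to C9. Acid then closes ring C and fixes C10 and C11.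

Key step: step 10

Atom labels: quinolones A and B are the two 7,8-dimethoxy-1-methylquinolin-2-one units, each with its own numbering. C9 is the CH(isobutyl) on A-C3, C10 the ring-fusion CH, C11 the CH(O1) on B-C3, and C12 the CMe2 carbon. Ring C is A-C3, A-C4, O1, C11, C10, C9. Ring D is B-C3, B-C4, O2, C12, C10, C11.

Stereochemical bookkeeping: the target is 9S,10S,11R, with H10/H11 cis and H9/H10 trans. A suprafacial shift from 11R with the chain cis to C11 gives 9S. The same alkene geometry is Z in ketone 15 and E in 16 and 17, because C11 outranks C12 only while it is a carbonyl carbon.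

Assumption: the target SMILES is taken as the absolute configuration.

Step 1
Reactants: 1 2,3-dimethoxyaniline
Product: 3 2,3-dimethoxy-N-methylaniline, via N-(methoxymethyl)aniline 2 (not isolated)
Conditions: (CH2O)n, NaOMe, MeOH, 25 °C; then NaBH4, 65 °C
Reagents that add atoms: paraformaldehyde (reacts as formaldehyde), C=O
Why: Stepwise reductive amination in which the aniline is first converted completely into its mono-adduct 2 and the hydride is added only afterwards, so that nitrogen receives one methyl group and not two.

Step 2
Reactants: 3 2,3-dimethoxy-N-methylaniline; 4 Meldrum's acid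
Product: 6 4-hydroxy-7,8-dimethoxy-1-methylquinolin-2(1H)-one (quinolinol), via malonamic acid 5 (not isolated)
Conditions: PhMe, 100 °C; evaporate; then P2O5 in MeSO3H (1:10 w/w), 70 °C
Reagents that add atoms: none
Why: Aminolysis of Meldrum's acid releases acetone and leaves malonamic acid 5, which P2O5/MeSO3H cyclises by intramolecular Friedel–Crafts acylation at the only free ortho position, a site activated by the para methoxy group.

Step 3
Reactants: 6 quinolinol
Product: 7 4-chloro-7,8-dimethoxy-1-methylquinolin-2(1H)-one
Conditions: POCl3 (neat), 95 °C; ice, aq NaOAc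
Reagents that add atoms: phosphoryl chloride POCl3, O=P(Cl)(Cl)Cl
Why: Deoxychlorination of the vinylogous acid hydroxyl, a standard conversion of N-alkyl-4-hydroxyquinolin-2-ones in which the N-methyl lactam carbonyl is restored on aqueous work-up.

Step 4
Reactants: 6 quinolinol; 8 3-methylbut-2-enoyl chloride
Product: 10 4-hydroxy-7,8-dimethoxy-1-methyl-3-(3-methylbut-2-enoyl)quinolin-2(1H)-one, via enol ester 9 (not isolated)
Conditions: Et3N, CH2Cl2, 0 °C; then DMAP (0.5 equiv), 25 °C; aq HCl work-up
Reagents that add atoms: none
Why: O-acylation of the acidic enol followed by DMAP-mediated O-to-C acyl migration (Fries-type shift of cyclic 1,3-dicarbonyl enol esters) is driven by the hydrogen-bonded tricarbonyl product, and any double-bond isomer of the acyl chain formed through a vinylketene converges in step 5.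

Step 5
Reactants: 10 3-acylquinolinol
Product: 11 ring-D chromanone 7,8-dimethoxy-2,2,6-trimethyl-2,3-dihydro-4H-pyrano[3,2-c]quinoline-4,5(6H)-dione
Conditions: MeSO3H (1 equiv), CH2Cl2, 25 °C
Reagents that add atoms: none
Why: Acid-catalysed intramolecular oxa-Michael addition (6-endo-trig) of the C4 hydroxyl to the beta,beta-dimethyl enone is helped by the gem-dimethyl effect and, being reversible, should settle on the isomer closed through O4, which keeps the more stable 2-quinolone lactam.

Step 6
Reactants: 11 ring-D chromanone; 12 isovaleraldehyde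
Product: 13 aldol 3-(1-hydroxy-3-methylbutyl) chromanone (diastereomer mixture)
Conditions: LiN(SiMe3)2, THF, −78 °C; then 12, −78 °C; AcOH quench at −78 °C
Reagents that add atoms: none
Why: Kinetic lithium enolate formation at C10, the only enolisable position, and aldol addition at a temperature low enough to hold back retro-oxa-Michael opening of ring D; the two new centres need no control because both vanish in step 7.

Step 7
Reactants: 13 aldol
Product: 15 (Z)-enone with the chain CH2 cis to the C11 carbonyl, via mesylate 14 (not isolated)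
Conditions: MsCl, Et3N, CH2Cl2, 0 °C; then DBU, 25 °C
Reagents that add atoms: none
Why: E1cB elimination of the mesylate completes the aldol condensation, the isomer with the chain cis to the carbonyl should prevail because the other forces the chain against the C12 gem-dimethyl group, and any minor isomer is removed by chromatography since it would lead to 9R.

Step 8
Reactants: 15 (Z)-enone
Product: 16 (4R,3E)-allylic alcohol (11R)
Conditions: (R)-2-methyl-CBS-oxazaborolidine (20 mol %), catecholborane, PhMe, −78 °C; MeOH, then aq NaOH work-up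
Reagents that add atoms: none
Why: Corey–Bakshi–Shibata reduction, run with catecholborane at low temperature to suppress uncatalysed lactam-directed and conjugate hydride delivery: the chain CH2 blocks the oxygen lone pair on the C10 side, so the catalyst boron should bind on the B-C3 side, treat the alkylidene arm as the large group and in the (R)-series deliver hydride to the face that gives 11R (sense to be verified by Mosher ester analysis, the (S)-catalyst being the remedy if it is opposite).

Step 9
Reactants: 16 (4R,3E)-allylic alcohol; 7 4-chloroquinolone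
Product: 17 (4R,3E)-4-(quinolon-4-yloxy) ring-D pyran (Claisen precursor)
Conditions: NaH, THF–DMF (5:1), 0 °C; then 7, 0 to 25 °C
Reagents that add atoms: none
Why: Addition–elimination (SNAr type) of the sodium alkoxide at C4 of the vinylogous carbamoyl chloride 7, a known reaction of 4-chloroquinolin-2-ones with alkoxides, never breaks the C11–O bond, so 11R is retained.

Step 10
Reactants: 17 Claisen precursor
Product: 19 ring-D chromene bearing 4-hydroxyquinolone A at (9S)-C9, via quinoline-2,4-dione tautomer 18 (not isolated)
Conditions: iPr2NEt (2 equiv), PhMe (0.02 M), 100 °C, base-washed glassware, Ar; aq NaH2PO4 work-up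
Reagents that add atoms: none
Why: A concerted suprafacial [3,3]-sigmatropic shift over A-C3=A-C4–O1–C11–C10=C9 gives dione 18, whose acidic A-C3–H enolises at once to 19; this is the aromatic Claisen rearrangement known for 4-allyloxyquinolin-2-ones, including 1,3-chirality transfer from secondary allyl ethers. No ring is closed: one C–C bond forms and the alkene moves into ring D. C9 is governed by two fixed elements, namely allylic 1,3-strain with the cis chain CH2, which holds O1 pseudoaxial on ring D so that A-C3 must reach C9 on the face that O1 leaves, and the alkene geometry, which decides where chain and hydrogen point; 11R with the chain cis to C11 gives 9S. Because C10–C11 is locked in ring D there is no second rotamer, and chair and boat arrays differ only at A-C3, whose configuration is erased by enolisation. The selectivity needed is the concerted shift over heterolysis of the allylic, ring-B-stabilised C11–O1 bond. A dilute non-polar medium, acid-free glass and iPr2NEt, which binds the acidic product and so stops autocatalysis and the abnormal Claisen pathway, are meant to secure it.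

Step 11
Reactants: 19 Claisen product
Product: 20 target CNP0275598.1
Conditions: p-TsOH·H2O (10 mol %), CH2Cl2, 25 °C
Reagents that add atoms: none
Why: Markovnikov protonation of the chromene at C10 gives the C11 cation stabilised by O2 through B-C4=B-C3 and the A-C4 hydroxyl captures it (intramolecular hydroalkoxylation closing six-membered ring C); with H9 turned towards the gem-dimethyl group, the rotamer of least allylic strain, quinolone A lies on the face that O1 left in step 10, so O1 returns there (11R) and the proton enters anti (10S, H10/H11 cis, H9/H10 trans), while the reversibility of protonation and of C11–O ionisation lets other isomers, including closure through the A-C2 oxygen, drain to this most stable one.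

Compound list
1 | 2,3-dimethoxyaniline | COc1cccc(N)c1OC | starting material
2 | 2,3-dimethoxy-N-(methoxymethyl)aniline | COCNc1cccc(OC)c1OC | intermediate
3 | 2,3-dimethoxy-N-methylaniline | CNc1cccc(OC)c1OC | intermediate
4 | Meldrum's acid (2,2-dimethyl-1,3-dioxane-4,6-dione) | CC1(C)OC(=O)CC(=O)O1 | starting material
5 | 3-[(2,3-dimethoxyphenyl)(methyl)amino]-3-oxopropanoic acid | COc1cccc(N(C)C(=O)CC(=O)O)c1OC | intermediate
6 | 4-hydroxy-7,8-dimethoxy-1-methylquinolin-2(1H)-one | COc1ccc2c(O)cc(=O)n(C)c2c1OC | intermediate
7 | 4-chloro-7,8-dimethoxy-1-methylquinolin-2(1H)-one | COc1ccc2c(Cl)cc(=O)n(C)c2c1OC | intermediate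
8 | 3-methylbut-2-enoyl chloride | CC(C)=CC(Cl)=O | starting material
9 | 7,8-dimethoxy-1-methyl-2-oxo-1,2-dihydroquinolin-4-yl 3-methylbut-2-enoate | COc1ccc2c(OC(=O)C=C(C)C)cc(=O)n(C)c2c1OC | intermediate
10 | 4-hydroxy-7,8-dimethoxy-1-methyl-3-(3-methylbut-2-enoyl)quinolin-2(1H)-one | COc1ccc2c(O)c(C(=O)C=C(C)C)c(=O)n(C)c2c1OC | intermediate
11 | 7,8-dimethoxy-2,2,6-trimethyl-2,3-dihydro-4H-pyrano[3,2-c]quinoline-4,5(6H)-dione | O=C1c2c(c3ccc(OC)c(OC)c3n(C)c2=O)OC(C)(C)C1 | intermediate
12 | isovaleraldehyde (3-methylbutanal) | CC(C)CC=O | starting material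
13 | 3-(1-hydroxy-3-methylbutyl)-7,8-dimethoxy-2,2,6-trimethyl-2,3-dihydro-4H-pyrano[3,2-c]quinoline-4,5(6H)-dione, diastereomer mixture | O=C1c2c(c3ccc(OC)c(OC)c3n(C)c2=O)OC(C)(C)C1C(O)CC(C)C | intermediate
14 | methanesulfonate of 13, diastereomer mixture | O=C1c2c(c3ccc(OC)c(OC)c3n(C)c2=O)OC(C)(C)C1C(OS(C)(=O)=O)CC(C)C | intermediate
15 | (3Z)-7,8-dimethoxy-2,2,6-trimethyl-3-(3-methylbutylidene)-2,3-dihydro-4H-pyrano[3,2-c]quinoline-4,5(6H)-dione | O=C1c2c(c3ccc(OC)c(OC)c3n(C)c2=O)OC(C)(C)/C1=C/CC(C)C | intermediate
16 | (3E,4R)-4-hydroxy-7,8-dimethoxy-2,2,6-trimethyl-3-(3-methylbutylidene)-3,4-dihydro-2H-pyrano[3,2-c]quinolin-5(6H)-one | O[C@H]1c2c(c3ccc(OC)c(OC)c3n(C)c2=O)OC(C)(C)/C1=C/CC(C)C | intermediate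
17 | (3E,4R)-4-[(7,8-dimethoxy-1-methyl-2-oxo-1,2-dihydroquinolin-4-yl)oxy]-7,8-dimethoxy-2,2,6-trimethyl-3-(3-methylbutylidene)-3,4-dihydro-2H-pyrano[3,2-c]quinolin-5(6H)-one | COc1ccc2c(O[C@H]3c4c(c5ccc(OC)c(OC)c5n(C)c4=O)OC(C)(C)/C3=C/CC(C)C)cc(=O)n(C)c2c1OC | intermediate
18 | quinoline-2,4(1H,3H)-dione tautomer of 19 (A-C3 configuration undefined, lost on enolisation) | COc1ccc2c(c1OC)N(C)C(=O)C([C@@H](CC(C)C)C1=Cc3c(c4ccc(OC)c(OC)c4n(C)c3=O)OC1(C)C)C2=O | intermediate
19 | 3-[(1S)-1-(4-hydroxy-7,8-dimethoxy-1-methyl-2-oxo-1,2-dihydroquinolin-3-yl)-3-methylbutyl]-7,8-dimethoxy-2,2,6-trimethyl-2H-pyrano[3,2-c]quinolin-5(6H)-one | COc1ccc2c(O)c(c(=O)n(C)c2c1OC)[C@@H](CC(C)C)C1=Cc2c(c3ccc(OC)c(OC)c3n(C)c2=O)OC1(C)C | intermediate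
20 | CNP0275598.1, (9S,10S,11R), rings C and D cis-fused, isobutyl trans to C12 | COc1ccc2c3c(c(=O)n(C)c2c1OC)[C@@H](CC(C)C)[C@H]1[C@@H](O3)c2c(c3ccc(OC)c(OC)c3n(C)c2=O)OC1(C)C | target

Total step count: 11.
Longest linear sequence: 10 steps (1, 2, 4, 5, 6, 7, 8, 9, 10, 11). Step 3 is a one-step branch from 6.

Steps most likely to fail

1. Step 10. Heterolysis of the C11–O1 bond to a contact ion pair may outrun the concerted shift. That would erode the chirality transfer and open a 1,4-elimination towards a diene.
Fallback: ring C is built by a domino Knoevenagel/hetero-Diels–Alder reaction, setting out from 6 and coming back at 20.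
   - Condensation of 6 with 3-methylbut-2-enal (ethylenediammonium diacetate, PhMe, 80 °C; Knoevenagel condensation, then oxa-6π electrocyclisation) should give the chromene 7,8-dimethoxy-2,2,6-trimethyl-2H-pyrano[3,2-c]quinolin-5(6H)-one F1.
   - A second portion of 6 and aldehyde 12 under the same catalyst form in situ the heterodiene 7,8-dimethoxy-1-methyl-3-(3-methylbutylidene)quinoline-2,4(1H,3H)-dione F2.
   - The O1=A-C4–A-C3=C9 unit of F2 adds across C10=C11 of F1, C9 to the nucleophilic C10 and O1 to C11. The cis ring fusion follows from the ring alkene.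
   - Brief treatment with p-TsOH as in step 11 equilibrates the adducts to the racemate of the target F3. Preparative chromatography on a chiral stationary phase then delivers 20.

2. Step 8. Both ketone substituents are flat sp2 arms, so facial discrimination may be poor. Hydride delivery directed by the neighbouring lactam oxygen may add a racemic background.
Fallback: resolution replaces asymmetric catalysis, setting out from 15 and coming back at 16.
   - Luche reduction (NaBH4, CeCl3·7H2O, MeOH, 0 °C) should give the racemic (3E)-allylic alcohol F4.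
   - Esterification with (S)-O-methylmandelic acid (DCC, DMAP, CH2Cl2, 0 °C) gives the (11R)-alcohol (S)-O-methylmandelate F5 and the (11S)-alcohol (S)-O-methylmandelate F6, which are separated on silica.
   - LiOH in aqueous THF at 0 °C cleaves F5 at the acyl carbon and returns 16.

3. Step 9. Attack of the hindered, pseudoaxial alkoxide on the chloroquinolone may be sluggish. Prolonged warming in the polar medium could start uncontrolled rearrangement or ionisation.
Fallback: the ether is made at the other bond, C11–O1, setting out from 15 and coming back at 17.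
   - The reduction of step 8 run with the (S)-catalyst should give the (3E,4S)-allylic alcohol F7.
   - Mitsunobu coupling of F7 with quinolinol 6 (PPh3, DIAD, PhMe, −20 to 0 °C) alkylates O4 of 6 with inversion at C11. The hindered oxygen then no longer has to act as the nucleophile.

Further compounds
F1 | step 10 | 7,8-dimethoxy-2,2,6-trimethyl-2H-pyrano[3,2-c]quinolin-5(6H)-one | COc1ccc2c3c(c(=O)n(C)c2c1OC)C=CC(C)(C)O3
F2 | step 10 | 7,8-dimethoxy-1-methyl-3-(3-methylbutylidene)quinoline-2,4(1H,3H)-dione | COc1ccc2c(c1OC)N(C)C(=O)C(=CCC(C)C)C2=O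
F3 | step 10 | racemate of the target (20 and its enantiomer) | COc1ccc2c3c(c(=O)n(C)c2c1OC)[C@@H](CC(C)C)[C@H]1[C@@H](O3)c2c(c3ccc(OC)c(OC)c3n(C)c2=O)OC1(C)C.COc1ccc2c3c(c(=O)n(C)c2c1OC)[C@H](CC(C)C)[C@@H]1[C@H](O3)c2c(c3ccc(OC)c(OC)c3n(C)c2=O)OC1(C)C
F4 | step 8 | racemic (3E)-4-hydroxy-7,8-dimethoxy-2,2,6-trimethyl-3-(3-methylbutylidene)-3,4-dihydro-2H-pyrano[3,2-c]quinolin-5(6H)-one | OC1c2c(c3ccc(OC)c(OC)c3n(C)c2=O)OC(C)(C)/C1=C/CC(C)C
F5 | step 8 | (S)-O-methylmandelate of the (11R)-alcohol | CO[C@H](C(=O)O[C@H]1c2c(c3ccc(OC)c(OC)c3n(C)c2=O)OC(C)(C)/C1=C/CC(C)C)c1ccccc1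
F6 | step 8 | (S)-O-methylmandelate of the (11S)-alcohol | CO[C@H](C(=O)O[C@@H]1c2c(c3ccc(OC)c(OC)c3n(C)c2=O)OC(C)(C)/C1=C/CC(C)C)c1ccccc1
F7 | step 9 | (3E,4S)-4-hydroxy-7,8-dimethoxy-2,2,6-trimethyl-3-(3-methylbutylidene)-3,4-dihydro-2H-pyrano[3,2-c]quinolin-5(6H)-one | O[C@@H]1c2c(c3ccc(OC)c(OC)c3n(C)c2=O)OC(C)(C)/C1=C/CC(C)C
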